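The route rests on disconnecting both phenolic C–O bonds of the catechol. The hydroxyls on C2 and C3 of the benzene ring, ortho and meta to the ester-bearing C1, are installed together by an arene dioxygenase, whose preference for the 2,3-edge of a monosubstituted benzene matches this pattern. Whole cells that also express the cis-dihydrodiol dehydrogenase should convert purchased allyl benzoate 1, a small ester that fits the active site, directly into allyl 2,3-dihydroxybenzoate 3. The allyl group supplies O–C1–C2 of the side chain. The C20 anteiso alkene 11, carrying the (S) stereocentre, is then joined at C2=C3 by cross-metathesis, followed by hydrogenation and desilylation.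

Key step: step 1

Remark: chain carbons are counted from the ester oxygen; after metathesis the allyl group keeps only C1 and C2 (its terminal CH2 leaves as ethene), so the partner is the C20 alkene (S)-17-methylnonadec-1-ene; the metathesis product is drawn as its E isomer although both isomers converge on hydrogenation; the recombinant strain is taken as an accessible biocatalyst.

Step 1
Reactants: 1 allyl benzoate
Product: 3 allyl 2,3-dihydroxybenzoate, via cis-dihydrodiol ester 2 (not isolated)
Conditions: recombinant whole cells (arene dioxygenase + cis-dihydrodiol dehydrogenase, IPTG-induced; the dioxygenase is chosen by screening for the (5S,6R)-diol 2), glucose, air, phosphate buffer pH 7, 30 °C, slow feed of 1; EtOAc extraction with ascorbic acid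
Reagents that add atoms: dioxygen, O=O
Why: The Rieske non-heme iron oxygenase, supplied with electrons from NADH through its reductase and ferredoxin, binds O2 at the mononuclear iron centre and delivers both oxygen atoms to the same face of the C2–C3 edge of the ring, giving cis-dihydrodiol 2; the NAD-dependent dehydrogenase then abstracts hydride from one carbinol carbon and the hydroxy-dienone so formed tautomerises to catechol 3, returning the NADH that the dioxygenase consumed. The closest known reactions are the arene dioxygenase dihydroxylation of small benzoate esters (methyl, ethyl, allyl) at the 2,3-positions and the direct conversion of monosubstituted benzenes into 3-substituted catechols by recombinant strains carrying both enzymes. No ring is closed and no stereocentre survives, since the two carbinol centres of 2 (5S,6R, dictated by the enzyme pocket) are erased on aromatisation. The step needs regioselectivity for C2/C3 over the ipso/ortho and meta/para edges and chemoselectivity over the allyl alkene and the ester: the pocket binds monosubstituted benzenes with the substituent next to the edge presented to iron, small esters are accepted where bulky ones are not, and dehydrogenation inside the cell should outpace dehydration of 2 to a monophenol. Slow feeding and prompt extraction in the presence of ascorbic acid limit catechol toxicity and autoxidation.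

Step 2
Reactants: 3 allyl 2,3-dihydroxybenzoate
Product: 4 allyl 2,3-bis(tert-butyldimethylsilyloxy)benzoate
Conditions: TBSCl (3 equiv), imidazole (6 equiv), DMF, rt → 40 °C
Reagents that add atoms: tert-butyldimethylsilyl chloride (TBSCl), CC(C)(C)[Si](C)(C)Cl
Why: Imidazole-mediated silylation (Corey protocol) through the N-silylimidazolium ion caps both phenols, excess reagent and gentle warming overcoming the hydrogen bond between the C2 hydroxyl and the ester carbonyl, so that no free catechol can later bind ruthenium, while ester and alkene are inert.

Step 3
Reactants: 5 11-bromoundec-1-ene; 6 1,4-dibromobutane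
Product: 8 15-bromopentadec-1-ene, via undec-10-enylmagnesium bromide 7 (not isolated)
Conditions: Mg, THF, 40 °C; then added slowly to 6 (4 equiv), Li2CuCl4 (3 mol %), THF, −10 → 0 °C
Reagents that add atoms: none
Why: Copper-catalysed Grignard–alkyl halide cross-coupling (Kochi coupling) transfers the primary alkyl group of 7 through an organocopper species onto one primary bromide of 6, slow addition to an excess of the dibromide holding double coupling down, while the remote terminal alkene is inert and surplus 6 is distilled off.

Step 4
Reactants: 9 (S)-1-bromo-2-methylbutane; 8 15-bromopentadec-1-ene
Product: 11 (S)-17-methylnonadec-1-ene, via (S)-2-methylbutylmagnesium bromide 10 (not isolated)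
Conditions: 9 (1.6 equiv), Mg, THF, 40 °C; then 8, Li2CuCl4 (3 mol %), THF, −10 °C → rt
Reagents that add atoms: none
Why: A second Kochi coupling joins a primary Grignard reagent to a primary bromide; the stereocentre of 9 lies β to the carbon–magnesium bond, takes part in no bond change and is carried into 11 with its (S) configuration intact, and the by-products from the excess Grignard reagent (2-methylbutane and its C10 homodimer) are volatile.

Step 5
Reactants: 4 allyl 2,3-bis(tert-butyldimethylsilyloxy)benzoate; 11 (S)-17-methylnonadec-1-ene
Product: 12 (2E,18S)-18-methylicos-2-en-1-yl 2,3-bis(tert-butyldimethylsilyloxy)benzoate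
Conditions: second-generation Grubbs catalyst RuCl2(=CHPh)(PCy3)(H2IMes) (5 mol %), 11 (2 equiv), 1,4-benzoquinone (10 mol %), CH2Cl2, 40 °C, argon sweep
Reagents that add atoms: none
Why: Olefin cross-metathesis by the Chauvin [2+2]/retro-[2+2] mechanism between two unhindered monosubstituted alkenes is driven by loss of ethene, the excess of 11 favouring the cross product (its hydrocarbon homodimer is easily separated and can be re-used), benzoquinone suppressing ruthenium hydride double-bond migration that would scramble the chain length, and the alkene geometry being irrelevant because the double bond is hydrogenated next.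

Step 6
Reactants: 12 (2E,18S)-18-methylicos-2-en-1-yl 2,3-bis(tert-butyldimethylsilyloxy)benzoate
Product: 13 (S)-18-methylicosyl 2,3-bis(tert-butyldimethylsilyloxy)benzoate
Conditions: H2 (1 atm), RhCl(PPh3)3 (5 mol %), toluene–EtOH, rt
Reagents that add atoms: none
Why: Homogeneous hydrogenation with RhCl(PPh3)3 (Wilkinson hydrogenation) saturates the disubstituted alkene of either geometry by oxidative addition of H2, alkene insertion and reductive elimination, without the allylic C–O hydrogenolysis common on heterogeneous palladium and without touching the arene, the ester, the silyl ethers or the remote stereocentre.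

Step 7
Reactants: 13 (S)-18-methylicosyl 2,3-bis(tert-butyldimethylsilyloxy)benzoate
Product: 14 gentiside H, (S)-18-methylicosyl 2,3-dihydroxybenzoate
Conditions: HF·pyridine, pyridine, THF, 0 °C → rt; pH 7 buffer work-up
Reagents that add atoms: none
Why: Fluoride-induced desilylation, driven by the strong Si–F bond, cleaves both aryl silyl ethers under buffered, mildly acidic conditions that leave the primary alkyl benzoate ester and the stereocentre untouched and keep the freed catechol from base-promoted air oxidation.

Compound list
1 | allyl benzoate (prop-2-en-1-yl benzoate) | C=CCOC(=O)c1ccccc1 | starting material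
2 | allyl (5S,6R)-5,6-dihydroxycyclohexa-1,3-diene-1-carboxylate (cis-dihydrodiol) | C=CCOC(=O)C1=CC=C[C@H](O)[C@@H]1O | intermediate
3 | allyl 2,3-dihydroxybenzoate | C=CCOC(=O)c1cccc(O)c1O | intermediate
4 | allyl 2,3-bis(tert-butyldimethylsilyloxy)benzoate | C=CCOC(=O)c1cccc(O[Si](C)(C)C(C)(C)C)c1O[Si](C)(C)C(C)(C)C | intermediate
5 | 11-bromoundec-1-ene | C=CCCCCCCCCCBr | starting material
6 | 1,4-dibromobutane | BrCCCCBr | starting material
7 | undec-10-enylmagnesium bromide | C=CCCCCCCCCC[Mg]Br | intermediate
8 | 15-bromopentadec-1-ene | C=CCCCCCCCCCCCCCBr | intermediate
9 | (S)-1-bromo-2-methylbutane | CC[C@H](C)CBr | starting material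
10 | (S)-2-methylbutylmagnesium bromide | CC[C@H](C)C[Mg]Br | intermediate
11 | (S)-17-methylnonadec-1-ene | CC[C@H](C)CCCCCCCCCCCCCCC=C | intermediate
12 | (2E,18S)-18-methylicos-2-en-1-yl 2,3-bis(tert-butyldimethylsilyloxy)benzoate (Z isomer expected alongside) | CC[C@H](C)CCCCCCCCCCCCCC/C=C/COC(=O)c1cccc(O[Si](C)(C)C(C)(C)C)c1O[Si](C)(C)C(C)(C)C | intermediate
13 | (S)-18-methylicosyl 2,3-bis(tert-butyldimethylsilyloxy)benzoate | CC[C@H](C)CCCCCCCCCCCCCCCCCOC(=O)c1cccc(O[Si](C)(C)C(C)(C)C)c1O[Si](C)(C)C(C)(C)C | intermediate
14 | gentiside H, (S)-18-methylicosyl 2,3-dihydroxybenzoate | CC[C@H](C)CCCCCCCCCCCCCCCCCOC(=O)c1cccc(O)c1O | target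

Total step count: 7. Longest linear sequence: 5 steps (steps 1, 2, 5, 6, 7 from 1; equally steps 3, 4, 5, 6, 7 from 5).

Steps most likely to fail

Step 1. Uptake or turnover of the ester by the cells may be poor, host esterases may hydrolyse the allyl ester, or the accumulating catechol may inhibit the culture, so that little product is formed. The fallback gives up the enzymatic oxidation and buys the two oxygens in place. It sets out from no compound of the route: purchased 2,3-dihydroxybenzoic acid F1 takes the place of 1. It is alkylated at the carboxylate only with allyl bromide (C=CCBr) and KHCO3 in DMF at rt, the weak base ionising the acid but not the phenols. This gives 3, where the route resumes at step 2.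

Step 5. Statistical homodimerisation of either partner, early catalyst death, or double-bond migration before metathesis (which would give chain-shortened homologues that cannot be separated) may erode the cross-coupling. The fallback attaches the chain by esterification instead of metathesis and sets out from 4 and from 9.
- Acid: 4 is deallylated with catalytic Pd(PPh3)4 and N-methylaniline in THF at rt to 2,3-bis(tert-butyldimethylsilyloxy)benzoic acid F2.
- Alcohol: Grignard reagent 10, made from 9 as in step 4 (2.5 equiv), is coupled with purchased 16-bromohexadecan-1-ol (OCCCCCCCCCCCCCCCCBr) under Li2CuCl4 catalysis in THF, the first equivalent forming the magnesium alkoxide. This gives (S)-18-methylicosan-1-ol F3.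
- Union: Mitsunobu esterification of F2 with F3 (PPh3, diisopropyl azodicarboxylate, THF, 0 °C → rt) gives 13 directly. Steps 5 and 6 are bypassed and the route resumes at step 7.

Step 3. Coupling at both ends of the dibromide, together with Wurtz-type homocoupling during Grignard formation, may consume the Grignard reagent and leave hydrocarbon mixtures that are hard to separate. The fallback differentiates the two chain ends chemically instead of statistically and sets out from 5. Grignard reagent 7 is coupled with purchased 1-bromo-4-chlorobutane (ClCCCCBr, 1.2 equiv; Li2CuCl4, THF, −10 °C), which should react at bromide only, to give 15-chloropentadec-1-ene F4. Finkelstein exchange (NaI, butanone, reflux) gives 15-iodopentadec-1-ene F5. F5 is coupled with 10 under the conditions of step 4 in place of 8, and the fallback comes back to the route at 11.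

Further compounds
F1 | step 1 | 2,3-dihydroxybenzoic acid (purchased) | O=C(O)c1cccc(O)c1O
F2 | step 5 | 2,3-bis(tert-butyldimethylsilyloxy)benzoic acid | O=C(O)c1cccc(O[Si](C)(C)C(C)(C)C)c1O[Si](C)(C)C(C)(C)C
F3 | step 5 | (S)-18-methylicosan-1-ol | CC[C@H](C)CCCCCCCCCCCCCCCCCO
F4 | step 3 | 15-chloropentadec-1-ene | C=CCCCCCCCCCCCCCCl
F5 | step 3 | 15-iodopentadec-1-ene | C=CCCCCCCCCCCCCCI
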